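**Retrosynthetic overview**
- The route rests on the imide bond N1–C1' between the nitrogen of the five-membered pyrrolidine-2,4-dione ring and the carbonyl carbon of the (E)-dodec-2-enoyl chain (alkene C2'=C3'). N1–C1' and C1'–C2' are made together at palladium from a lactam N–H, CO and (E)-1-iodoundec-1-ene.
- The C3–acetyl bond is disconnected last: removal of the 4-methoxybenzyl enol ether, then O-acetylation and O-to-C acetyl shift on the N-enoyl tetramic acid.
- The only ring is formed first, from Boc-D-leucine and Meldrum's acid (C5 comes from D-leucine). It is then masked as the 4-O-(4-methoxybenzyl) ether and freed of Boc.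
- The alkenyl iodide comes from 1-undecyne by hydrozirconation and iodination.

Key step: step 5

Remark: compounds 5, 14 and 16 are written as the 4-hydroxy (enol) tautomers of the pyrrolidine-2,4-diones; the tautomers equilibrate and are treated as one compound.

**Route**

Step 1
Reactants: 1 Boc-D-leucine; 2 Meldrum's acid
Product: 5 tert-butyl (R)-3-hydroxy-2-isobutyl-5-oxo-2,5-dihydro-1H-pyrrole-1-carboxylate, via acyl Meldrum's acid 3 (not isolated), via acylketene 4 (not isolated)
Conditions: DCC, DMAP, CH2Cl2, 0 °C to rt; filter, wash with 5% aq. KHSO4; then EtOAc, reflux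
Reagents that add atoms: none
Why: Carbodiimide C-acylation of Meldrum's acid gives 3, which on heating loses acetone and CO2 to acylketene 4 that the carbamate N–H traps by intramolecular acylation (tetramic acid synthesis through an acyl Meldrum's acid), the C5 stereocentre being carried unchanged from D-leucine.

Step 2
Reactants: 5 tert-butyl (R)-3-hydroxy-2-isobutyl-5-oxo-2,5-dihydro-1H-pyrrole-1-carboxylate; 6 4-methoxybenzyl alcohol
Product: 7 tert-butyl (R)-2-isobutyl-3-[(4-methoxybenzyl)oxy]-5-oxo-2,5-dihydro-1H-pyrrole-1-carboxylate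
Conditions: PPh3, DIAD, THF, 0 °C to rt
Reagents that add atoms: none
Why: Mitsunobu reaction in which the acidic 4-enol is alkylated on oxygen by the alkoxyphosphonium ion of the primary benzylic alcohol, a known way to 4-O-alkyl tetramates that does not touch C5.

Step 3
Reactants: 7 tert-butyl (R)-2-isobutyl-3-[(4-methoxybenzyl)oxy]-5-oxo-2,5-dihydro-1H-pyrrole-1-carboxylate
Product: 8 (R)-5-isobutyl-4-[(4-methoxybenzyl)oxy]-1,5-dihydro-2H-pyrrol-2-one
Conditions: Mg(ClO4)2 (0.2 equiv), MeCN, 50 °C
Reagents that add atoms: none
Why: Lewis-acid-mediated cleavage of an N-acyl carbamate, in which magnesium chelates the two imide-type carbonyls and the tert-butyl group leaves as isobutene with loss of CO2, under conditions mild enough to spare the acid-labile 4-methoxybenzyl enol ether.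

Step 4
Reactants: 9 1-undecyne
Product: 11 (E)-1-iodoundec-1-ene, via (E)-undec-1-enylzirconocene chloride 10 (not isolated)
Conditions: Cp2Zr(H)Cl, THF, rt; then I2, THF, 0 °C
Reagents that add atoms: iodine, [I][I]
Why: Hydrozirconation of the terminal alkyne is a syn addition that places zirconium on the terminal carbon, and iododezirconation proceeds with retention, so the E iodide should result.

Step 5
Reactants: 8 (R)-5-isobutyl-4-[(4-methoxybenzyl)oxy]-1,5-dihydro-2H-pyrrol-2-one; 11 (E)-1-iodoundec-1-ene; 12 carbon monoxide
Product: 13 (R)-1-[(E)-dodec-2-enoyl]-5-isobutyl-4-[(4-methoxybenzyl)oxy]-1,5-dihydro-2H-pyrrol-2-one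
Conditions: Pd(OAc)2 (5 mol %), Xantphos (7.5 mol %), Cs2CO3 (1.5 equiv), CO (1 atm), toluene, 70 °C
Reagents that add atoms: none
Why: Pd(OAc)2 is reduced in the flask to zerovalent palladium, which adds oxidatively to the C–I bond of 11 with retention of the E geometry; CO inserts to give a divalent acylpalladium iodide held by Xantphos (forming C1'–C2'), the carbonate-deprotonated lactam nitrogen of 8 displaces iodide, and C–N reductive elimination forms N1–C1'. The closest known reaction type is the Heck-type aminocarbonylation of aryl and alkenyl halides with amide, lactam and oxazolidinone N–H partners, which gives imides. No ring is closed and no stereocentre is created. The step needs carbonylative coupling to win over direct N-alkenylation, which the CO atmosphere and the wide-bite-angle Xantphos should secure by making insertion fast; it needs the E alkene to be kept, which follows because the acyl group is built on the metal and never exists as a free enoyl halide or vinylketene; and it needs the C5 configuration to be kept, for which a heterogeneous carbonate base in toluene should reach the N–H but not the less acidic C5–H. The 4-methoxybenzyl enol ether keeps the acidic, chelating β-dicarbonyl masked, so it should neither bind palladium nor compete as an O- or C-nucleophile.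

Step 6
Reactants: 13 (R)-1-[(E)-dodec-2-enoyl]-5-isobutyl-4-[(4-methoxybenzyl)oxy]-1,5-dihydro-2H-pyrrol-2-one
Product: 14 (R)-1-[(E)-dodec-2-enoyl]-4-hydroxy-5-isobutyl-1,5-dihydro-2H-pyrrol-2-one
Conditions: TFA, anisole (5 equiv), CH2Cl2, 0 °C
Reagents that add atoms: none
Why: Acidolysis of the 4-methoxybenzyl enol ether by ionisation to the stabilised benzylic cation, which anisole captures by Friedel–Crafts alkylation so that it cannot alkylate the nucleophilic C3; the imide and the enoyl alkene are stable to anhydrous acid.

Step 7
Reactants: 14 (R)-1-[(E)-dodec-2-enoyl]-4-hydroxy-5-isobutyl-1,5-dihydro-2H-pyrrol-2-one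
Product: 16 reutericyclin C, via 4-O-acetyl enol ester 15 (not isolated)
Conditions: AcOH, DCC, DMAP (1.5 equiv), CH2Cl2, 0 °C to rt; dilute aq. HCl work-up
Reagents that add atoms: acetic acid, CC(=O)O
Why: Steglich O-acylation of the 4-enol gives 15, and DMAP then carries the acetyl group from oxygen to C3 (Fries-type O-to-C acyl migration, the standard 3-acylation of tetramic acids), driven by formation of the chelated tricarbonyl and leaving C5 untouched.

**Compound list**
1 | Boc-D-leucine, (R)-2-[(tert-butoxycarbonyl)amino]-4-methylpentanoic acid | CC(C)C[C@@H](NC(=O)OC(C)(C)C)C(=O)O | starting material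
2 | Meldrum's acid, 2,2-dimethyl-1,3-dioxane-4,6-dione | CC1(C)OC(=O)CC(=O)O1 | starting material
3 | acyl Meldrum's acid, tert-butyl (R)-[1-(2,2-dimethyl-4,6-dioxo-1,3-dioxan-5-ylidene)-1-hydroxy-4-methylpentan-2-yl]carbamate | CC(C)C[C@@H](NC(=O)OC(C)(C)C)C(O)=C1C(=O)OC(C)(C)OC1=O | intermediate
4 | acylketene, tert-butyl (R)-(6-methyl-1,3-dioxohept-1-en-4-yl)carbamate | CC(C)C[C@@H](NC(=O)OC(C)(C)C)C(=O)C=C=O | intermediate
5 | tert-butyl (R)-3-hydroxy-2-isobutyl-5-oxo-2,5-dihydro-1H-pyrrole-1-carboxylate | O=C1C=C(O)[C@@H](CC(C)C)N1C(=O)OC(C)(C)C | intermediate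
6 | 4-methoxybenzyl alcohol | COc1ccc(CO)cc1 | starting material
7 | tert-butyl (R)-2-isobutyl-3-[(4-methoxybenzyl)oxy]-5-oxo-2,5-dihydro-1H-pyrrole-1-carboxylate | O=C1C=C(OCc2ccc(OC)cc2)[C@@H](CC(C)C)N1C(=O)OC(C)(C)C | intermediate
8 | (R)-5-isobutyl-4-[(4-methoxybenzyl)oxy]-1,5-dihydro-2H-pyrrol-2-one | O=C1C=C(OCc2ccc(OC)cc2)[C@@H](CC(C)C)N1 | intermediate
9 | 1-undecyne | CCCCCCCCCC#C | starting material
10 | (E)-undec-1-enylzirconocene chloride | CCCCCCCCC/C=C/[Zr+2]Cl.[cH-]1cccc1.[cH-]1cccc1 | intermediate
11 | (E)-1-iodoundec-1-ene | CCCCCCCCC/C=C/I | intermediate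
12 | carbon monoxide | [C-]#[O+] | starting material
13 | (R)-1-[(E)-dodec-2-enoyl]-5-isobutyl-4-[(4-methoxybenzyl)oxy]-1,5-dihydro-2H-pyrrol-2-one | CCCCCCCCC/C=C/C(=O)N1C(=O)C=C(OCc2ccc(OC)cc2)[C@H]1CC(C)C | intermediate
14 | (R)-1-[(E)-dodec-2-enoyl]-4-hydroxy-5-isobutyl-1,5-dihydro-2H-pyrrol-2-one | CCCCCCCCC/C=C/C(=O)N1C(=O)C=C(O)[C@H]1CC(C)C | intermediate
15 | (R)-1-[(E)-dodec-2-enoyl]-2-isobutyl-5-oxo-2,5-dihydro-1H-pyrrol-3-yl acetate | CCCCCCCCC/C=C/C(=O)N1C(=O)C=C(OC(C)=O)[C@H]1CC(C)C | intermediate
16 | reutericyclin C, (R)-3-acetyl-1-[(E)-dodec-2-enoyl]-4-hydroxy-5-isobutyl-1,5-dihydro-2H-pyrrol-2-one | CCCCCCCCC/C=C/C(=O)N1C(=O)C(C(C)=O)=C(O)[C@H]1CC(C)C | target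

**Step count**
Total steps: 7. Longest linear sequence: 6 steps (1, 2, 3, 5, 6, 7 from Boc-D-leucine); step 4 is a one-step side branch.

**Steps most likely to fail**

Step 5. The weakly nucleophilic lactam nitrogen may capture the acylpalladium species too slowly, so that the catalyst decays or the acyl intermediate is lost to adventitious water. The carbonate may also erode the C5 configuration of the N-acylated product, or cleave the new imide. Fallback, from 8 back to 13: commercial (E)-dodec-2-enoic acid F1 is converted with pentafluorophenol and DCC in EtOAc into pentafluorophenyl (E)-dodec-2-enoate F2. Lactam 8 is deprotonated at nitrogen with n-BuLi in THF at −78 °C and acylated with F2 to give 13. No tertiary amine is present, so the vinylketene path to the deconjugated isomer is closed, and the low temperature should protect C5.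

Step 7. DMAP may cleave the exocyclic N-enoyl group by transacylation, or add in conjugate fashion to the enoyl unit, and the O-to-C acetyl migration may stall at the enol ester. Fallback, from 14 back to 16: direct Lewis-acid C-acylation with acetyl chloride in BF3·OEt2 at 70 °C should give the difluoroboron chelate of the 3-acetyl tetramic acid F3. Heating F3 in methanol removes boron and gives 16, with no nucleophilic amine present at any point.

Step 3. Carbamate cleavage may be incomplete, or the 4-methoxybenzyl enol ether may be lost under the Lewis acid at 50 °C. Fallback, from 5 back to 8, replacing steps 2 and 3: the order of events is reversed. TFA in CH2Cl2 removes Boc from 5 to give (R)-5-isobutylpyrrolidine-2,4-dione F4. A Mitsunobu reaction of F4 with alcohol 6 (PPh3, DIAD, THF) then alkylates the far more acidic enol oxygen in preference to the lactam N–H and gives 8 directly, so no carbamate has to be removed in the presence of the 4-methoxybenzyl group.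

**Further compounds**
F1 | step 5 | (E)-dodec-2-enoic acid (bought, not made) | CCCCCCCCC/C=C/C(=O)O
F2 | step 5 | pentafluorophenyl (E)-dodec-2-enoate | CCCCCCCCC/C=C/C(=O)Oc1c(F)c(F)c(F)c(F)c1F
F3 | step 7 | difluoroboron chelate of 16, boron bound to the C4 oxygen and the acetyl oxygen | CCCCCCCCC/C=C/C(=O)N1C(=O)C2=C(C)O[B-](F)(F)[O+]=C2[C@H]1CC(C)C
F4 | step 3 | (R)-5-isobutylpyrrolidine-2,4-dione | O=C1CC(=O)[C@@H](CC(C)C)N1
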